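## Structural features

The target is an eremophilane-type sesquiterpenoid diester: a cis-fused decalin in which ring A (C1–C5, C10) and ring B (C5–C10) share the C5–C10 bond. Ring A carries the C3 senecioate, the C4 secondary methyl and the C5 angular methyl; ring B carries the C7 isopropenyl group, the C8 ketone and the C9 angelate. There are six stereocentres, five of them contiguous (C3–C4–C5–C10–C9) and C7 across the ketone. Both methyls, H10, the C9 oxygen and the C7 isopropenyl group lie on one face and the C3 oxygen on the other; the absolute configuration is 3R,4R,5R,7R,9R,10S. In the chair–chair conformer with C1 equatorial on ring B, the substituents at C3, C4, C7 and C9 are all equatorial, so C7 and C9, next to the ketone, can be left to thermodynamic control, whereas C3, C4, the quaternary C5 and C10 must be set deliberately and in the absolute sense. The fragile groups are the angelate (Z to E isomerisation to the tiglate), the β,γ-unsaturated ketone (migration of the isopropenyl double bond into conjugation), the α-acyloxy ketone (epimerisation, acyl shift) and the senecioate (deconjugation). The real difficulty is the vicinal C4/C5 pair with the quaternary angular methyl on a cis ring fusion, in one enantiomeric series, together with an end game that spares the sensitive groups. The key step exploits ring B: C5 (quaternary, methyl) stands 1,4 to the C8 carbonyl with oxygen on C9. That is the pattern left when a 2,3-dioxygenated diene (C7=C8–C9=C10) adds to a 2-methyl enone (C5=C6) whose carbonyl C4 lies in the C1–C4 tether, so that forming C6–C7 and C5–C10 closes rings A and B together.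

## Logic of the disconnections

The C9–O acyl bond of 30 is cut first, giving 27 and 28. The angelate is the group most easily lost, so it is attached last; the cut removes one ester and leaves a single free hydroxyl. The forward step must acylate a hindered α-hydroxy ketone without isomerising the Z double bond and without enough base to move the isopropenyl double bond into conjugation.

The C9 hydroxyl of 27 is traced to the 4-methoxybenzyl ether 26 (benzylic C–O bond). The ether keeps the two ring B oxygens distinct from the diene stage onward, so a free acyloin never exists during enolate chemistry. The demand is an oxidative deprotection that spares two alkenes, an ester and the ketone.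

The isopropenyl group of 26 is cut at C7–C11 after formal hydration of C11=C12 to 25, an aldol retron of ketone 21 and 22. This removes three carbons and the C7 stereocentre, which is equatorial next to the ketone and may be left to equilibrium. The forward steps need enolisation toward C7 and not toward the ether-bearing C9, tolerance of the senecioate, and a dehydration that takes a methyl hydrogen and not H7.

The C3–O acyl bond of 21 is cut to 19 and 20. The senecioate is put on as soon as the C3 hydroxyl has served as a directing group; the demand is acylation without deconjugation.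

In 19 the C4–H bond is cut to the allylic alcohol 18 (H2 across C4=C15), 18 is traced to 17 by restoring both O–Si bonds (C3 and C8), and 17 to ketone 16 by cutting C4=C15. This removes the C4 and C9 stereocentres and C15 and returns ring B to the enediol diether that a cycloaddition leaves. The forward steps must methylenate a ketone flanked by the quaternary C5, free the C3 hydroxyl and the C8 ketone in one fluoride step, and deliver hydrogen to C4 from the face of the C3 hydroxyl so that the C4 methyl ends up cis to the angular methyl.

The key cut opens C6–C7 and C5–C10 of 16 and unzips rings A and B to the acyclic trienone 15. Two rings, two C–C bonds and the C5/C10 pair are traded for a chain with one stereocentre, C3. An achiral trienone would need a chiral Lewis acid to choose the enone face. A 2-methyl enone has neither an α-hydrogen nor a formyl hydrogen for the contact that organises enones on cationic oxazaborolidines, and the bis-enol ether diene is acid-labile, so that control cannot be defended. Face selection is therefore moved into the substrate: 15 carries the C3 oxygen of the target as a silyl ether on the tether carbon next to the ketone, and TIPS replaces TBS on the dienol ether. The disconnection, the bonds formed and the carbon skeletons of 15 and 16 are unchanged. The forward step demands the endo transition state (cis fusion), control of the enone face by C3, and survival of the diene.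

The C4–C5 bond of 15 is cut to the N-methoxy-N-methylamide 12 and 13. The enone is unveiled last because diene and enone cannot be stored in one molecule; the demand is a single addition to the amide and a cold, neutral work-up.

The O–Si bond of the dienol ether in 12 is cut, which turns C7=C8 back into the methyl ketone 11; the forward enolisation must take a proton from the methyl group only.

The C9=C10 double bond of 11 is cut to aldehyde 7 and phosphonate 10. This joins tether and diene half convergently and fixes the diene geometry; the olefination must place the chain trans to the acetyl group.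

The C9–O bond of 10 is cut to 8 and 9, a carbenoid O–H insertion in the forward sense that brings in the C9 oxygen already protected.

The aldehyde of 7 is traced to the terminal alkene of 5 (one carbon lost), the silyl ether of 5 to alcohol 4, and the amide of 4 to ester 3. These are functional-group changes that need only chemoselectivity.

The C1–C2 bond of 3 is cut to 1 and 2. Compound 1 supplies C2–C4 and the C3 stereocentre, the single source of absolute configuration; the forward step must open the epoxide at its CH2 carbon faster than 2 attacks the ester.

## Other disconnections considered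

Alternative 1: The cut is the C7–C8 bond of ring B. The forward key step would be a carbonyl-ene cyclisation: Me2AlCl activates the C8 aldehyde of the ring A aldehyde A1 (prenyl on C5, CH2CHO on C10, C3 ketal), C7 of the prenyl alkene bonds to C8, and an allylic methyl hydrogen passes to oxygen, giving the cis-decalin alcohol A2.
- In its favour: the closed, chair-like ene transition state is highly predictable, and it delivers the isopropenyl group at C7 as the non-conjugated alkene directly. On this point it is better than the chosen plan, which needs an aldol addition and a regioselective dehydration (steps 14 and 15).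
- Against it here: only one ring and one C–C bond are formed, so ring A with C4, the quaternary C5 and C10 must be built beforehand in the absolute sense. C9 carries no oxygen in A2, so the C8 ketone would have to be oxidised at C9 against the more acidic, allylic H7. The C3 ketal must later be reduced with a C8 ketone present.
- Comparison: on mechanism it is the equal or the better of the chosen step (no endo/exo question). On structure it sets fewer of the hard centres (none of C4, C5, C10). On step economy it would be longer, because both the precursor and the C9/C3 adjustments cost steps.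

Alternative 2: The cut is C5–C6, paired with reconnection of C3 to C8. The forward key step would be the anionic oxy-Cope rearrangement (KH, 18-crown-6) of the 2-vinylbicyclo[2.2.2]octenol A3, which forms C5–C6, breaks C3–C8 and gives the cis-octalenone A4 as its C8 enolate.
- In its favour: the [3,3] shift in a rigid bicycle is stereospecific, so the cis fusion and the quaternary C5 are guaranteed; here it is better than a cycloaddition that depends on an endo preference. A3 would be only a few steps from a simple phenol (oxidative dearomatisation in methanol, cycloaddition, vinyl addition), so the route to the bicyclic core is shorter than the chosen one, also a point in its favour. The C8 ketone and C9 oxygen arrive in the right places.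
- Against it here: nothing in A3 fixes the absolute configuration, so a resolution or an asymmetric variant must be added. Ethylene is a poor partner for the masked quinone, and a surrogate adds steps. C9 arrives at the ketone level and must be unmasked and reduced selectively next to the C8 ketone. The C3=C4 alkene of A4 still needs a face-selective hydroboration on a cis-decalin whose two faces are not clearly differentiated.
- Comparison: better on the reliability of the ring fusion and on steps to the core. Worse on absolute control and on the C3/C4 and C9 adjustments, which the chosen plan settles by chiral-pool substrate control and a directed hydrogenation. Overall length would be similar once resolution is counted.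

Alternative 3: The cut is C4–C5 and C1–C10 (ring A). The forward key step would be the Diels–Alder addition of silyloxydiene A6 across the methyl-substituted double bond of quinone A5, giving the cis-fused endo adduct A7.
- In its favour: it is intermolecular and fully convergent from two very simple partners in one step, better than the chosen plan in steps to the bicycle. Regiochemistry and endo selectivity of quinone cycloadditions are dependable, and enantioselective catalysis of quinone Diels–Alder reactions with silyloxydienes is an established reaction type. Absolute control by a catalyst is therefore better founded here than it would be for a catalyst-controlled version of the chosen intramolecular step, and equal to the substrate control actually chosen. The C4 methyl and the C3 oxygen come with the diene.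
- Against it here: the C4 methyl is epimeric and must be inverted through the C3 ketone. Ring B is over-oxidised: the C6 carbonyl next to the quaternary C5 must be removed entirely, the C9 ketone reduced with the right sense, the C8 methoxy enone converted into the saturated ketone, and the isopropenyl group still added. Three carbonyls have to be told apart.
- Comparison: better on convergence and on precedent for the key step. Worse on redox economy and on functional-group differentiation. Overall it would be longer than the chosen plan.

Key step: step 9

Remark on structure: the diene geometry the cycloaddition needs (tether trans to C8 across C9=C10, an E-diene in the Diels–Alder sense) is Z by the sequence rule, because the ether oxygen on C9 outranks C8; the trienone is therefore named 7Z.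

Remark on design: 15 keeps the 2-methyl-8-alkoxy-9-silyloxydeca-1,7,9-trien-3-one skeleton and 16 the cis-fused 5-methyloctalin-4-one skeleton; the only changes are the silyloxy group on tether carbon C3 and TIPS in place of TBS on the dienol ether.

Assumption: 2, 8 and 13 are bought as commercial reagents (13 is otherwise made from 2-bromopropene and magnesium, 8 by diazo transfer to dimethyl (2-oxopropyl)phosphonate).

## Route

Step 1
Reactants: 1 methyl (2R)-oxirane-2-carboxylate; 2 allylmagnesium chloride
Product: 3 methyl (2R)-2-hydroxyhex-5-enoate
Conditions: CuI (10 mol %), THF, −78 °C, slow addition of 2; aq. NH4Cl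
Reagents that add atoms: none
Why: Copper-catalysed SN2 opening of the glycidic epoxide at its CH2 carbon; at −78 °C the organocopper species should open the activated epoxide faster than the magnesium reagent adds to the ester. C2 is not touched, so the R configuration is carried over.

Step 2
Reactants: 3 methyl (2R)-2-hydroxyhex-5-enoate
Product: 4 (2R)-2-hydroxy-N-methoxy-N-methylhex-5-enamide
Conditions: MeNHOMe·HCl, i-PrMgCl, THF, −20 to 0 °C
Reagents that add atoms: N,O-dimethylhydroxylamine hydrochloride, CNOC.Cl
Why: Direct aminolysis of the ester by the magnesium amide of N,O-dimethylhydroxylamine (Weinreb amide synthesis); the hydroxyl is held as its magnesium alkoxide, which also protects the stereocentre from enolisation.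

Step 3
Reactants: 4 (2R)-2-hydroxy-N-methoxy-N-methylhex-5-enamide
Product: 5 (2R)-2-(tert-butyldimethylsilyloxy)-N-methoxy-N-methylhex-5-enamide
Conditions: TBSCl, imidazole, DMF, rt
Reagents that add atoms: tert-butyldimethylsilyl chloride, CC(C)(C)[Si](C)(C)Cl
Why: Standard silylation of a secondary alcohol. The TBS ether blocks oxa-Michael addition to the later enone, does not chelate the Lewis acid of step 9, and leaves with fluoride together with the enol silane in step 11.

Step 4
Reactants: 5 (2R)-2-(tert-butyldimethylsilyloxy)-N-methoxy-N-methylhex-5-enamide
Product: 7 (2R)-2-(tert-butyldimethylsilyloxy)-N-methoxy-N-methyl-5-oxopentanamide, via ozonide 6 (not isolated)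
Conditions: O3, CH2Cl2, −78 °C; then PPh3, −78 °C to rt
Reagents that add atoms: ozone, [O-][O+]=O
Why: Ozonolysis with reductive work-up cleaves the only C=C bond to the aldehyde; the amide and the silyl ether are inert.

Step 5
Reactants: 8 dimethyl (1-diazo-2-oxopropyl)phosphonate; 9 4-methoxybenzyl alcohol
Product: 10 dimethyl [1-(4-methoxybenzyloxy)-2-oxopropyl]phosphonate
Conditions: Rh2(OAc)4 (1 mol %), toluene, 80 °C, slow addition of 8
Reagents that add atoms: none
Why: Rhodium carbenoid O–H insertion: the diazo ketophosphonate loses N2 on the catalyst and the electrophilic carbenoid inserts into the O–H bond of the alcohol, which installs the C9 oxygen already protected.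

Step 6
Reactants: 7 (2R)-2-(tert-butyldimethylsilyloxy)-N-methoxy-N-methyl-5-oxopentanamide; 10 dimethyl [1-(4-methoxybenzyloxy)-2-oxopropyl]phosphonate
Product: 11 (2R,5Z)-2-(tert-butyldimethylsilyloxy)-N-methoxy-6-(4-methoxybenzyloxy)-N-methyl-7-oxooct-5-enamide
Conditions: LiCl, DBU, MeCN, 0 °C to rt
Reagents that add atoms: none
Why: Horner–Wadsworth–Emmons olefination under mild LiCl/amine conditions; the aldehyde residue should end up trans to the acetyl group (Z by the sequence rule), as is usual for α-heteroatom-substituted β-ketophosphonates. The α-silyloxy amide is not acidic enough to be epimerised.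

Step 7
Reactants: 11 (2R,5Z)-2-(tert-butyldimethylsilyloxy)-N-methoxy-6-(4-methoxybenzyloxy)-N-methyl-7-oxooct-5-enamide
Product: 12 (2R,5Z)-2-(tert-butyldimethylsilyloxy)-N-methoxy-6-(4-methoxybenzyloxy)-N-methyl-7-(triisopropylsilyloxy)octa-5,7-dienamide
Conditions: TIPSOTf, Et3N, CH2Cl2, −78 to 0 °C
Reagents that add atoms: triisopropylsilyl trifluoromethanesulfonate, CC(C)[Si](C(C)C)(C(C)C)OS(=O)(=O)C(F)(F)F
Why: Soft enolisation of the methyl ketone (silyl triflate and amine) removes a methyl proton and gives the cross-conjugated 2-silyloxydiene; the bulky TIPS group makes the dienol ether robust to handling and to the Lewis acid of step 9.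

Step 8
Reactants: 12 (2R,5Z)-2-(tert-butyldimethylsilyloxy)-N-methoxy-6-(4-methoxybenzyloxy)-N-methyl-7-(triisopropylsilyloxy)octa-5,7-dienamide; 13 isopropenylmagnesium bromide
Product: 15 (4R,7Z)-4-(tert-butyldimethylsilyloxy)-8-(4-methoxybenzyloxy)-2-methyl-9-(triisopropylsilyloxy)deca-1,7,9-trien-3-one, via bromomagnesium hemiaminal chelate 14 (not isolated)
Conditions: THF, −40 to 0 °C; pH 7 phosphate buffer, −20 °C; used at once
Reagents that add atoms: none
Why: Weinreb ketone synthesis: the Grignard reagent adds once and the chelate 14 holds until the buffered quench, so neither over-addition nor conjugate addition to the enone can occur. The cold neutral work-up preserves the dienol ether and keeps the trienone from cyclising without control.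

Step 9
Reactants: 15 (4R,7Z)-4-(tert-butyldimethylsilyloxy)-8-(4-methoxybenzyloxy)-2-methyl-9-(triisopropylsilyloxy)deca-1,7,9-trien-3-one
Product: 16 cis-fused (3R,5S,10S)-3-(tert-butyldimethylsilyloxy)-9-(4-methoxybenzyloxy)-5-methyl-8-(triisopropylsilyloxy)octal-8-en-4-one (target numbering)
Conditions: Me2AlCl (1.2 equiv), CH2Cl2, −78 to −40 °C; Et3N, then aq. NaHCO3
Reagents that add atoms: none
Why: Me2AlCl binds the C4 carbonyl and lowers the enone LUMO; C7, the nucleophilic terminus of the silyl enol ether, bonds to C6 and the C5–C10 bond follows in the same asynchronous [4+2] event. The closest known reaction type is the Lewis-acid-promoted type 1 intramolecular Diels–Alder reaction of 1,7,9-decatrien-3-ones to cis-fused octalones. Ring B is the cyclohexene ring of the cycloaddition itself; ring A closes in the fused mode because the four-atom tether C1–C4 links diene terminus C10 to dienophile carbon C5 through a chair-like six-membered array. The cis relation of C5 and C10 follows from the endo position of the tether carbonyl under the diene, combined with the diene geometry fixed in step 6 (tether trans to C8). The absolute sense comes from C3: ring closure needs the s-cis enone, in which C3 lies next to the C5 methyl, so the chair turns the C3 hydrogen toward that methyl and puts the silyloxy group equatorial, which leaves one enone face open and sets the 5-methyl and H10 trans to the C3 oxygen. Regiochemistry is enforced by the tether and reinforced by the polarity match of donor diene and acceptor enone. The step therefore needs endo over exo selectivity, which Lewis acid activation at low temperature should secure, and survival of the diene, which the TIPS group and the aprotic, HCl-scavenging aluminium reagent should secure.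

Step 10
Reactants: 16 cis-fused (3R,5S,10S)-3-(tert-butyldimethylsilyloxy)-9-(4-methoxybenzyloxy)-5-methyl-8-(triisopropylsilyloxy)octal-8-en-4-one
Product: 17 cis-fused (3R,5S,10S)-3-(tert-butyldimethylsilyloxy)-9-(4-methoxybenzyloxy)-5-methyl-4-methylene-8-(triisopropylsilyloxy)octal-8-ene (target numbering)
Conditions: Cp2Ti(μ-CH2)(μ-Cl)AlMe2, pyridine (cat.), THF–toluene, −40 °C to rt
Reagents that add atoms: Tebbe reagent Cp2Ti(μ-CH2)(μ-Cl)AlMe2, C[Al-]1(C)C[Ti](C2C=CC=C2)(C2C=CC=C2)[Cl+]1
Why: Tebbe methylenation: the titanium methylidene is small and non-basic, so it should olefinate the hindered, enolisable α-silyloxy ketone without epimerising C3; the enol ethers are not attacked.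

Step 11
Reactants: 17 cis-fused (3R,5S,10S)-3-(tert-butyldimethylsilyloxy)-9-(4-methoxybenzyloxy)-5-methyl-4-methylene-8-(triisopropylsilyloxy)octal-8-ene
Product: 18 cis-fused (3R,5S,9R,10S)-3-hydroxy-9-(4-methoxybenzyloxy)-5-methyl-4-methylenedecal-8-one (target numbering)
Conditions: Bu4NF, THF, 0 °C to rt; aq. NH4Cl
Reagents that add atoms: none
Why: Fluoride cleaves both O–Si bonds in one operation: the C3 silyl ether gives the allylic alcohol and the enol silane gives the C8 ketone. C9 is protonated under reversible, basic conditions and should favour the equatorial 9β ether; any 9-epimer converges in step 12.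

Step 12
Reactants: 18 cis-fused (3R,5S,9R,10S)-3-hydroxy-9-(4-methoxybenzyloxy)-5-methyl-4-methylenedecal-8-one
Product: 19 cis-fused (3R,4R,5R,9R,10S)-3-hydroxy-9-(4-methoxybenzyloxy)-4,5-dimethyldecal-8-one (target numbering)
Conditions: H2 (1 atm), [Ir(cod)(PCy3)(py)]PF6 (5 mol %), CH2Cl2, rt; then DBU (0.2 equiv), rt
Reagents that add atoms: none
Why: Hydroxyl-directed hydrogenation: the cationic iridium catalyst binds the C3 hydroxyl and delivers H2 to the only C=C bond from the same face, so H4 is cis to the hydroxyl and the C4 methyl cis to the angular methyl. Catalytic DBU then equilibrates C9, the only epimerisable centre, to the equatorial β-ether.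

Step 13
Reactants: 19 cis-fused (3R,4R,5R,9R,10S)-3-hydroxy-9-(4-methoxybenzyloxy)-4,5-dimethyldecal-8-one; 20 3-methylbut-2-enoyl chloride
Product: 21 cis-fused (3R,4R,5R,9R,10S)-9-(4-methoxybenzyloxy)-4,5-dimethyl-3-(3-methylbut-2-enoyloxy)decal-8-one (target numbering)
Conditions: pyridine, DMAP (cat.), CH2Cl2, 0 °C to rt
Reagents that add atoms: none
Why: Acylation of the equatorial secondary alcohol through the acylpyridinium ion; pyridine is used in place of a trialkylamine to avoid vinylketene formation and deconjugation of the senecioate.

Step 14
Reactants: 21 cis-fused (3R,4R,5R,9R,10S)-9-(4-methoxybenzyloxy)-4,5-dimethyl-3-(3-methylbut-2-enoyloxy)decal-8-one; 22 acetone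
Product: 25 cis-fused (3R,4R,5R,7R,9R,10S)-7-(2-hydroxypropan-2-yl)-9-(4-methoxybenzyloxy)-4,5-dimethyl-3-(3-methylbut-2-enoyloxy)decal-8-one (target numbering), via lithium enolate 23 (not isolated), via chlorozinc enolate 24 (not isolated)
Conditions: LiN(SiMe3)2, THF, −78 °C; ZnCl2; 22, −78 to −40 °C; aq. NH4Cl
Reagents that add atoms: none
Why: Directed aldol addition: the hindered amide base should remove a C7 proton (the CH2 side, away from the ether-bearing C9) faster than it attacks the senecioate, and the zinc enolate adds to acetone to give a chelated aldolate that resists retro-aldol cleavage. Because the addition is reversible, C7 should settle with the new group equatorial (β).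

Step 15
Reactants: 25 cis-fused (3R,4R,5R,7R,9R,10S)-7-(2-hydroxypropan-2-yl)-9-(4-methoxybenzyloxy)-4,5-dimethyl-3-(3-methylbut-2-enoyloxy)decal-8-one
Product: 26 (3R,4R,5R,7R,9R,10S)-9-(4-methoxybenzyloxy)-3-(3-methylbut-2-enoyloxy)eremophil-11-en-8-one
Conditions: SOCl2, pyridine, CH2Cl2, −20 to 0 °C
Reagents that add atoms: none
Why: Dehydration of the tertiary alcohol through its chlorosulfite: pyridine removes one of the six methyl hydrogens in an E2 step and gives the less substituted alkene under non-acidic, non-equilibrating conditions, which should avoid the conjugated 7(11)-enone.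

Step 16
Reactants: 26 (3R,4R,5R,7R,9R,10S)-9-(4-methoxybenzyloxy)-3-(3-methylbut-2-enoyloxy)eremophil-11-en-8-one
Product: 27 (3R,4R,5R,7R,9R,10S)-9-hydroxy-3-(3-methylbut-2-enoyloxy)eremophil-11-en-8-one
Conditions: DDQ, CH2Cl2–pH 7 buffer (10:1), 0 °C to rt
Reagents that add atoms: none
Why: Oxidative cleavage of the 4-methoxybenzyl ether by DDQ (hydride abstraction at the benzylic carbon, hydrolysis of the oxocarbenium ion) at neutral pH; alkenes, ester and ketone are inert and C9 keeps its configuration.

Step 17
Reactants: 27 (3R,4R,5R,7R,9R,10S)-9-hydroxy-3-(3-methylbut-2-enoyloxy)eremophil-11-en-8-one; 28 angelic acid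
Product: 30 (3R,4R,5R,7R,9R,10S)-9-[(Z)-2-methylbut-2-enoyloxy]-3-(3-methylbut-2-enoyloxy)eremophil-11-en-8-one (the target), via mixed anhydride 29 (not isolated)
Conditions: 28, 2,4,6-trichlorobenzoyl chloride, Et3N, toluene, rt; then 27, toluene, 75 °C
Reagents that add atoms: none
Why: Yamaguchi-type esterification through the mixed anhydride 29 without DMAP, so that the hydroxyl attacks the unhindered angeloyl carbonyl and no nucleophilic catalyst can add to the Z double bond and isomerise it.

## Compound list

1 | methyl (2R)-oxirane-2-carboxylate | COC(=O)[C@H]1CO1 | starting material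
2 | allylmagnesium chloride | C=CC[Mg]Cl | starting material
3 | methyl (2R)-2-hydroxyhex-5-enoate | COC(=O)[C@H](O)CCC=C | intermediate
4 | (2R)-2-hydroxy-N-methoxy-N-methylhex-5-enamide | CON(C)C(=O)[C@H](O)CCC=C | intermediate
5 | (2R)-2-(tert-butyldimethylsilyloxy)-N-methoxy-N-methylhex-5-enamide | CON(C)C(=O)[C@H](O[Si](C)(C)C(C)(C)C)CCC=C | intermediate
6 | ozonide of 5, (2R)-2-(tert-butyldimethylsilyloxy)-N-methoxy-N-methyl-4-(1,2,4-trioxolan-3-yl)butanamide | CON(C)C(=O)[C@H](O[Si](C)(C)C(C)(C)C)CCC1OCOO1 | intermediate (not isolated)
7 | (2R)-2-(tert-butyldimethylsilyloxy)-N-methoxy-N-methyl-5-oxopentanamide | CON(C)C(=O)[C@H](O[Si](C)(C)C(C)(C)C)CCC=O | intermediate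
8 | dimethyl (1-diazo-2-oxopropyl)phosphonate | COP(=O)(OC)C(=[N+]=[N-])C(C)=O | starting material
9 | 4-methoxybenzyl alcohol | COc1ccc(CO)cc1 | starting material
10 | dimethyl [1-(4-methoxybenzyloxy)-2-oxopropyl]phosphonate (racemic) | COP(=O)(OC)C(OCc1ccc(OC)cc1)C(C)=O | intermediate
11 | (2R,5Z)-2-(tert-butyldimethylsilyloxy)-N-methoxy-6-(4-methoxybenzyloxy)-N-methyl-7-oxooct-5-enamide | CON(C)C(=O)[C@H](O[Si](C)(C)C(C)(C)C)CC/C=C(OCc1ccc(OC)cc1)/C(C)=O | intermediate
12 | (2R,5Z)-2-(tert-butyldimethylsilyloxy)-N-methoxy-6-(4-methoxybenzyloxy)-N-methyl-7-(triisopropylsilyloxy)octa-5,7-dienamide | CON(C)C(=O)[C@H](O[Si](C)(C)C(C)(C)C)CC/C=C(OCc1ccc(OC)cc1)/C(=C)O[Si](C(C)C)(C(C)C)C(C)C | intermediate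
13 | isopropenylmagnesium bromide | CC(=C)[Mg]Br | starting material
14 | bromomagnesium hemiaminal chelate from 12 and 13 | C=C(C)C(O[Mg]Br)(N(C)OC)[C@H](O[Si](C)(C)C(C)(C)C)CC/C=C(OCc1ccc(OC)cc1)/C(=C)O[Si](C(C)C)(C(C)C)C(C)C | intermediate (not isolated)
15 | (4R,7Z)-4-(tert-butyldimethylsilyloxy)-8-(4-methoxybenzyloxy)-2-methyl-9-(triisopropylsilyloxy)deca-1,7,9-trien-3-one (key-step precursor) | C=C(C)C(=O)[C@H](O[Si](C)(C)C(C)(C)C)CC/C=C(OCc1ccc(OC)cc1)/C(=C)O[Si](C(C)C)(C(C)C)C(C)C | intermediate
16 | cis-fused (3R,5S,10S)-3-(tert-butyldimethylsilyloxy)-9-(4-methoxybenzyloxy)-5-methyl-8-(triisopropylsilyloxy)octal-8-en-4-one, target numbering; 5-methyl and H10 cis, C3 oxygen trans to them (key-step product) | C1C[C@@]2(C)[C@H](CC[C@@H](O[Si](C)(C)C(C)(C)C)C2=O)C(OCc3ccc(OC)cc3)=C1O[Si](C(C)C)(C(C)C)C(C)C | intermediate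
17 | cis-fused (3R,5S,10S)-3-(tert-butyldimethylsilyloxy)-9-(4-methoxybenzyloxy)-5-methyl-4-methylene-8-(triisopropylsilyloxy)octal-8-ene | C1C[C@@]2(C)[C@H](CC[C@@H](O[Si](C)(C)C(C)(C)C)C2=C)C(OCc3ccc(OC)cc3)=C1O[Si](C(C)C)(C(C)C)C(C)C | intermediate
18 | cis-fused (3R,5S,9R,10S)-3-hydroxy-9-(4-methoxybenzyloxy)-5-methyl-4-methylenedecal-8-one | C1C[C@@]2(C)[C@H](CC[C@@H](O)C2=C)[C@@H](OCc3ccc(OC)cc3)C1=O | intermediate
19 | cis-fused (3R,4R,5R,9R,10S)-3-hydroxy-9-(4-methoxybenzyloxy)-4,5-dimethyldecal-8-one | C1C[C@@]2(C)[C@H](CC[C@@H](O)[C@@H]2C)[C@@H](OCc3ccc(OC)cc3)C1=O | intermediate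
20 | 3-methylbut-2-enoyl chloride (senecioyl chloride) | CC(C)=CC(Cl)=O | starting material
21 | cis-fused (3R,4R,5R,9R,10S)-9-(4-methoxybenzyloxy)-4,5-dimethyl-3-(3-methylbut-2-enoyloxy)decal-8-one | C1C[C@@]2(C)[C@H](CC[C@@H](OC(=O)C=C(C)C)[C@@H]2C)[C@@H](OCc3ccc(OC)cc3)C1=O | intermediate
22 | acetone | CC(C)=O | starting material
23 | lithium C7–C8 enolate of 21 | C=1C[C@@]2(C)[C@H](CC[C@@H](OC(=O)C=C(C)C)[C@@H]2C)[C@@H](OCc3ccc(OC)cc3)C=1O[Li] | intermediate (not isolated)
24 | chlorozinc C7–C8 enolate of 21 | C=1C[C@@]2(C)[C@H](CC[C@@H](OC(=O)C=C(C)C)[C@@H]2C)[C@@H](OCc3ccc(OC)cc3)C=1O[Zn]Cl | intermediate (not isolated)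
25 | cis-fused (3R,4R,5R,7R,9R,10S)-7-(2-hydroxypropan-2-yl)-9-(4-methoxybenzyloxy)-4,5-dimethyl-3-(3-methylbut-2-enoyloxy)decal-8-one | CC(C)(O)[C@H]1C[C@@]2(C)[C@H](CC[C@@H](OC(=O)C=C(C)C)[C@@H]2C)[C@@H](OCc3ccc(OC)cc3)C1=O | intermediate
26 | (3R,4R,5R,7R,9R,10S)-9-(4-methoxybenzyloxy)-3-(3-methylbut-2-enoyloxy)eremophil-11-en-8-one | C=C(C)[C@H]1C[C@@]2(C)[C@H](CC[C@@H](OC(=O)C=C(C)C)[C@@H]2C)[C@@H](OCc3ccc(OC)cc3)C1=O | intermediate
27 | (3R,4R,5R,7R,9R,10S)-9-hydroxy-3-(3-methylbut-2-enoyloxy)eremophil-11-en-8-one | C=C(C)[C@H]1C[C@@]2(C)[C@H](CC[C@@H](OC(=O)C=C(C)C)[C@@H]2C)[C@@H](O)C1=O | intermediate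
28 | angelic acid, (Z)-2-methylbut-2-enoic acid | C/C=C(/C)C(=O)O | starting material
29 | (Z)-2-methylbut-2-enoic 2,4,6-trichlorobenzoic anhydride | C/C=C(/C)C(=O)OC(=O)c1c(Cl)cc(Cl)cc1Cl | intermediate (not isolated)
30 | (3R,4R,5R,7R,9R,10S)-9-[(Z)-2-methylbut-2-enoyloxy]-3-(3-methylbut-2-enoyloxy)eremophil-11-en-8-one (CNP0164025.2) | C=C(C)[C@H]1C[C@@]2(C)[C@H](CC[C@@H](OC(=O)C=C(C)C)[C@@H]2C)[C@@H](OC(=O)/C(C)=C\C)C1=O | target

## Step count and least certain steps

Total step count: 17. Longest linear sequence: 16 steps (steps 1–4 and 6–17; step 5 is the side branch).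

Step 9 (key step). The most likely failures are erosion of the endo preference, which would give trans-fused adduct through the exo transition state, and loss of the silyl dienol ether by protodesilylation before cycloaddition. The cause is that the isolated trienone must survive handling and a stoichiometric aluminium halide while its most electron-rich enol ether is exposed. Fallback: the trienone would be generated under neutral conditions in the flask in which it cyclises, without any promoter. Setting out from 12, reduction with i-Bu2AlH (THF, −78 °C) would give (2R,5Z)-2-(tert-butyldimethylsilyloxy)-6-(4-methoxybenzyloxy)-7-(triisopropylsilyloxy)octa-5,7-dienal F1. Addition of 13 would give the dienyl carbinol (4R,7Z)-4-(tert-butyldimethylsilyloxy)-8-(4-methoxybenzyloxy)-2-methyl-9-(triisopropylsilyloxy)deca-1,7,9-trien-3-ol F2 as both carbinol epimers. Oxidation with Dess–Martin periodinane and pyridine (CH2Cl2, 0 °C) would form 15 in solution, which would cyclise thermally on warming to room temperature and come back to the route at 16.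

Step 1. The likely failure is competing addition of the allyl Grignard reagent to the ester, since allylmagnesium halides add to esters fast even at −78 °C. Fallback: setting out from 1, the well-behaved copper-catalysed opening with vinylmagnesium bromide (CuI, THF, −78 °C) would give methyl (2R)-2-hydroxypent-4-enoate F3. Amidation as in step 2 would give (2R)-2-hydroxy-N-methoxy-N-methylpent-4-enamide F4, and silylation as in step 3 would give (2R)-2-(tert-butyldimethylsilyloxy)-N-methoxy-N-methylpent-4-enamide F5. Hydroboration with 9-BBN and oxidation with NaBO3·4H2O would give (2R)-2-(tert-butyldimethylsilyloxy)-5-hydroxy-N-methoxy-N-methylpentanamide F6, and Dess–Martin oxidation would come back to the route at 7, one step longer.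

Step 10. The likely failure is incomplete methylenation, because C4 is flanked by the quaternary C5 and the silyloxy-bearing C3. Fallback: a Peterson olefination with a small nucleophile. Setting out from 16, Me3SiCH2Li with CeCl3 (THF, −78 °C) would give the β-hydroxysilane cis-fused (3R,5S,10S)-3-(tert-butyldimethylsilyloxy)-4-hydroxy-9-(4-methoxybenzyloxy)-5-methyl-8-(triisopropylsilyloxy)-4-[(trimethylsilyl)methyl]octal-8-ene F7, and syn elimination with KH (THF, 0 °C to rt) would come back to the route at 17.

Step 15 (with step 14). The likely failures are elimination toward C7 or later migration of the double bond into conjugation with the ketone, and retro-aldol cleavage during activation; H7 is acidic and the conjugated enone is the more stable isomer. Fallback: setting out from 21, the lithium enolate 23 would be coupled directly with 2-bromopropene under palladium catalysis (Pd2(dba)3, P(t-Bu)3, THF, rt), a known α-alkenylation of ketone enolates, coming back to the route at 26 and replacing steps 14 and 15. It makes no compound outside the list, none F0.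

Step 17. The likely failures are Z to E isomerisation of the angeloyl group to the tiglate and base-induced conjugation of the isopropenyl ketone during the heated acylation. Fallback: build the Z double bond on the ester. Setting out from 27, esterification with 2-[bis(2,2,2-trifluoroethoxy)phosphoryl]propanoic acid (DCC, DMAP) would give the phosphonopropanoate (3R,4R,5R,7R,9R,10S)-9-{2-[bis(2,2,2-trifluoroethoxy)phosphoryl]propanoyloxy}-3-(3-methylbut-2-enoyloxy)eremophil-11-en-8-one F8. A Still–Gennari olefination with acetaldehyde (KN(SiMe3)2, 18-crown-6, THF, −78 °C) would then come back to the route at 30.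

## Further compounds

F1 | step 9 | (2R,5Z)-2-(tert-butyldimethylsilyloxy)-6-(4-methoxybenzyloxy)-7-(triisopropylsilyloxy)octa-5,7-dienal | O=C[C@H](O[Si](C)(C)C(C)(C)C)CC/C=C(OCc1ccc(OC)cc1)/C(=C)O[Si](C(C)C)(C(C)C)C(C)C
F2 | step 9 | (4R,7Z)-4-(tert-butyldimethylsilyloxy)-8-(4-methoxybenzyloxy)-2-methyl-9-(triisopropylsilyloxy)deca-1,7,9-trien-3-ol (both C3 epimers) | C=C(C)C(O)[C@H](O[Si](C)(C)C(C)(C)C)CC/C=C(OCc1ccc(OC)cc1)/C(=C)O[Si](C(C)C)(C(C)C)C(C)C
F3 | step 1 | methyl (2R)-2-hydroxypent-4-enoate | COC(=O)[C@H](O)CC=C
F4 | step 1 | (2R)-2-hydroxy-N-methoxy-N-methylpent-4-enamide | CON(C)C(=O)[C@H](O)CC=C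
F5 | step 1 | (2R)-2-(tert-butyldimethylsilyloxy)-N-methoxy-N-methylpent-4-enamide | CON(C)C(=O)[C@H](O[Si](C)(C)C(C)(C)C)CC=C
F6 | step 1 | (2R)-2-(tert-butyldimethylsilyloxy)-5-hydroxy-N-methoxy-N-methylpentanamide | CON(C)C(=O)[C@H](O[Si](C)(C)C(C)(C)C)CCCO
F7 | step 10 | cis-fused (3R,5S,10S)-3-(tert-butyldimethylsilyloxy)-4-hydroxy-9-(4-methoxybenzyloxy)-5-methyl-8-(triisopropylsilyloxy)-4-[(trimethylsilyl)methyl]octal-8-ene (C4 epimers) | C1C[C@@]2(C)[C@H](CC[C@@H](O[Si](C)(C)C(C)(C)C)C2(O)C[Si](C)(C)C)C(OCc3ccc(OC)cc3)=C1O[Si](C(C)C)(C(C)C)C(C)C
F0 | step 15 | none | none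
F8 | step 17 | (3R,4R,5R,7R,9R,10S)-9-{2-[bis(2,2,2-trifluoroethoxy)phosphoryl]propanoyloxy}-3-(3-methylbut-2-enoyloxy)eremophil-11-en-8-one | C=C(C)[C@H]1C[C@@]2(C)[C@H](CC[C@@H](OC(=O)C=C(C)C)[C@@H]2C)[C@@H](OC(=O)C(C)P(=O)(OCC(F)(F)F)OCC(F)(F)F)C1=O
A1 | alternative 1 | ring A aldehyde with C3 ethylene ketal, C4 methyl, C5 methyl and prenyl, C10 CH2CHO (target numbering) | CC(C)=CC[C@@]1(C)[C@H](CCC2(OCCO2)[C@@H]1C)CC=O
A2 | alternative 1 | cis-decalin C8 alcohol with C7 isopropenyl and C3 dioxolane | C=C(C)[C@H]1C[C@@]2(C)[C@H](CCC3(OCCO3)[C@@H]2C)C[C@@H]1O
A3 | alternative 2 | 3,3-dimethoxy-5,6-dimethyl-2-vinylbicyclo[2.2.2]oct-5-en-2-ol, vinyl syn to the C5=C6 bridge | C=C[C@@]1(O)[C@@H]2CC[C@@H](C(C)=C2C)C1(OC)OC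
A4 | alternative 2 | cis-fused 9,9-dimethoxy-4,5-dimethyloctal-3-en-8-one (target numbering) | C1C[C@@]2(C)[C@H](CCC=C2C)C(OC)(OC)C1=O
A5 | alternative 3 | 2-methoxy-5-methyl-1,4-benzoquinone | COC1=CC(=O)C(C)=CC1=O
A6 | alternative 3 | (3Z)-3-(tert-butyldimethylsilyloxy)penta-1,3-diene | C/C=C(\O[Si](C)(C)C(C)(C)C)C=C
A7 | alternative 3 | cis-fused endo adduct with C3 silyl enol ether, C6 and C9 ketones and C8 methoxy enone (C4 methyl epimeric) | COC1=CC(=O)[C@@]2(C)[C@H](CC=C(O[Si](C)(C)C(C)(C)C)[C@H]2C)C1=O
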